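**Strategy**

1. Numbering follows the tridecane chain: C1 is the benzylic CH2, C2 the acetoxy carbon, C3–C7 the five methylenes, C8 the ketone carbon. The retrosynthesis first masks the phenol as a benzyl ether, then cuts the C2–C3 bond to give a racemic 1-bromo-2-arylethyl acetate and undec-1-en-6-one.
2. The bromo acetate is opened at its C2–O and C2–Br bonds to an arylacetaldehyde and acetyl bromide, and the aldehyde is cut at C1–C2 back to 3-hydroxy-5-methoxybenzaldehyde. The keto olefin is cut at C7–C8 into hexanoyl chloride and 5-bromopent-1-ene.
3. Forward, the chain is joined in the order C7–C8 (Weinreb ketone synthesis), C1–C2 (Wittig one-carbon homologation), C2–O/C2–Br (acyl bromide addition), C2–C3 (nickel-hydride hydroalkylation), followed by debenzylation. No ring is formed; the benzene ring is bought.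
4. The enabling feature is C2 itself: an acetylated dialkyl carbinol carbon whose neighbours C1 and C3 are both CH2, too alike for a ketone reduction to tell apart. It can instead be addressed as an α-acetoxyalkyl radical and joined to the terminal olefin carbon (the future C3) of a chain whose C8 ketone lies five carbons away.
5. The single stereocentre, (R) at C2, is set in that coupling by a chiral bis(oxazoline)–nickel catalyst that funnels both enantiomers of the bromide into one product. Nothing later touches it.

Key step: step 7

Assumption: which enantiomer of the bis(oxazoline) ligand delivers the (R) acetate is taken to be settled by a trial coupling on a model aldehyde, and the route is written with that enantiomer.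

**Route**

Step 1
Reactants: 1 hexanoyl chloride
Product: 2 N-methoxy-N-methylhexanamide
Conditions: MeNH(OMe)·HCl, K2CO3, CH2Cl2/H2O, 0 °C to rt
Reagents that add atoms: N,O-dimethylhydroxylamine hydrochloride, CNOC.Cl
Why: Schotten–Baumann N-acylation of the hydroxylamine by the acid chloride is fast in the two-phase system and stops cleanly at the Weinreb amide, the carbonate taking up both equivalents of HCl.

Step 2
Reactants: 2 N-methoxy-N-methylhexanamide; 3 5-bromopent-1-ene
Product: 6 undec-1-en-6-one, via pent-4-enylmagnesium bromide 4 (not isolated), via magnesium chelate 5 (not isolated)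
Conditions: 3, Mg turnings, cat. I2, THF, rt; then 2, THF, 0 °C; 1 M aq HCl, 0 °C
Reagents that add atoms: none
Why: Weinreb ketone synthesis, in which the Grignard reagent 4 adds only once because the tetrahedral adduct is held as the five-membered magnesium chelate 5 until the acidic quench, so the ketone is released when no organometallic is left and the terminal olefin is untouched.

Step 3
Reactants: 7 3-hydroxy-5-methoxybenzaldehyde
Product: 8 3-(benzyloxy)-5-methoxybenzaldehyde
Conditions: BnBr, K2CO3, DMF, rt
Reagents that add atoms: benzyl bromide, BrCc1ccccc1
Why: Williamson ether synthesis on the phenoxide installs a benzyl group that is inert to the ylide, the acyl bromide and the nickel–silane conditions and is removed by hydrogenolysis at the end.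

Step 4
Reactants: 8 3-(benzyloxy)-5-methoxybenzaldehyde; 9 (methoxymethyl)triphenylphosphonium chloride
Product: 11 1-(benzyloxy)-3-methoxy-5-(2-methoxyethenyl)benzene as an E/Z mixture, via methoxymethylene ylide 10 (not isolated)
Conditions: 9, KOtBu, THF, 0 °C; then 8, 0 °C to rt
Reagents that add atoms: none
Why: Wittig olefination of the non-enolisable aromatic aldehyde by the methoxymethylene ylide 10 adds the carbon that becomes C2, and the olefin geometry is of no consequence because the double bond disappears in the next step.

Step 5
Reactants: 11 1-(benzyloxy)-3-methoxy-5-(2-methoxyethenyl)benzene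
Product: 12 2-[3-(benzyloxy)-5-methoxyphenyl]acetaldehyde
Conditions: 2 M aq HCl, THF, 45 °C, argon; crude aldehyde taken on the same day
Reagents that add atoms: water, O
Why: Acid-catalysed enol ether hydrolysis (C-protonation, hydration of the oxocarbenium ion, loss of methanol) unmasks the arylacetaldehyde, while both aryl ethers are stable to dilute acid at this temperature.

Step 6
Reactants: 12 2-[3-(benzyloxy)-5-methoxyphenyl]acetaldehyde; 13 acetyl bromide
Product: 14 rac-2-[3-(benzyloxy)-5-methoxyphenyl]-1-bromoethyl acetate
Conditions: 13 (1.05 equiv), ZnBr2 (2 mol%), CH2Cl2, −20 °C; volatiles removed cold, residue used at once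
Reagents that add atoms: none
Why: Lewis-acid-catalysed addition of the acyl bromide across the aldehyde C=O (1-bromoalkyl ester formation) is fast at low temperature and gives the new centre as a racemate, which is all the stereoconvergent coupling requires, while the short cold contact time spares the benzyl ether and limits loss of HBr.

Step 7
Reactants: 14 rac-2-[3-(benzyloxy)-5-methoxyphenyl]-1-bromoethyl acetate; 6 undec-1-en-6-one (1.5 equiv)
Product: 15 (2R)-1-[3-(benzyloxy)-5-methoxyphenyl]-8-oxotridecan-2-yl acetate
Conditions: NiBr2·glyme (10 mol%), chiral C2-symmetric bis(oxazoline) ligand (12 mol%, enantiomer giving R), (EtO)3SiH, K3PO4·H2O, THF/DMA, 0 °C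
Reagents that add atoms: none
Why: The divalent nickel bromide precatalyst is converted by the silane and phosphate into a ligated nickel hydride that inserts the terminal olefin of 6 anti-Markovnikov to a primary alkylnickel; bromine-atom abstraction from either enantiomer of 14 by a low-valent nickel species gives the same planar α-acetoxyalkyl radical, which is captured to a trivalent dialkylnickel that reductively eliminates the C2–C3 bond. The closest known reaction type is the nickel-hydride-catalysed enantioconvergent hydroalkylation of terminal olefins with racemic 1-bromoalkyl esters made from aldehydes and acyl bromides, the olefin version of the stereoconvergent alkyl–alkyl Negishi coupling. No ring is closed. The new stereocentre C2 is controlled by the catalyst alone: the chiral bis(oxazoline) on nickel, aided by coordination of the acetate carbonyl, fixes the face on which the prochiral radical is captured and eliminated, and the ligand enantiomer is chosen to give (R). The step needs anti-Markovnikov hydrometalation without chain walking, which the unhindered monosubstituted olefin (three methylenes away from the ketone) secures, and chemoselectivity over the dialkyl ketone, the aryl ethers and the acetate, none of which should react with the nickel–silane system at 0 °C. Loss of HBr from 14 is held back by the weak heterogeneous base and the low temperature.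

Step 8
Reactants: 15 (2R)-1-[3-(benzyloxy)-5-methoxyphenyl]-8-oxotridecan-2-yl acetate
Product: 16 (2R)-1-(3-hydroxy-5-methoxyphenyl)-8-oxotridecan-2-yl acetate
Conditions: H2 (1 atm), 10% Pd/C, EtOAc, rt
Reagents that add atoms: none
Why: Heterogeneous catalytic hydrogenolysis cleaves only the benzylic C–O bond of the aryl benzyl ether, since the dialkyl ketone, the methyl ether and the acetate at the non-benzylic C2 are inert to H2 over Pd/C at one atmosphere, so the (R) centre is untouched.

**Compound list**

1 | hexanoyl chloride | CCCCCC(Cl)=O | starting material
2 | N-methoxy-N-methylhexanamide | CCCCCC(=O)N(C)OC | intermediate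
3 | 5-bromopent-1-ene | C=CCCCBr | starting material
4 | pent-4-enylmagnesium bromide (not isolated) | C=CCCC[Mg]Br | intermediate
5 | bromomagnesium salt of 6-[methoxy(methyl)amino]undec-1-en-6-ol, the tetrahedral chelate (not isolated) | CCCCCC(O[Mg]Br)(CCCC=C)N(C)OC | intermediate
6 | undec-1-en-6-one | C=CCCCC(=O)CCCCC | intermediate
7 | 3-hydroxy-5-methoxybenzaldehyde | COc1cc(O)cc(C=O)c1 | starting material
8 | 3-(benzyloxy)-5-methoxybenzaldehyde | COc1cc(OCc2ccccc2)cc(C=O)c1 | intermediate
9 | (methoxymethyl)triphenylphosphonium chloride | COC[P+](c1ccccc1)(c1ccccc1)c1ccccc1.[Cl-] | starting material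
10 | (methoxymethylidene)triphenylphosphorane (not isolated) | COC=P(c1ccccc1)(c1ccccc1)c1ccccc1 | intermediate
11 | 1-(benzyloxy)-3-methoxy-5-(2-methoxyethenyl)benzene, E/Z mixture | COC=Cc1cc(OC)cc(OCc2ccccc2)c1 | intermediate
12 | 2-[3-(benzyloxy)-5-methoxyphenyl]acetaldehyde | O=CCc1cc(OC)cc(OCc2ccccc2)c1 | intermediate
13 | acetyl bromide | CC(Br)=O | starting material
14 | rac-2-[3-(benzyloxy)-5-methoxyphenyl]-1-bromoethyl acetate | CC(=O)OC(Br)Cc1cc(OC)cc(OCc2ccccc2)c1 | intermediate
15 | (2R)-1-[3-(benzyloxy)-5-methoxyphenyl]-8-oxotridecan-2-yl acetate | CCCCCC(=O)CCCCC[C@H](Cc1cc(OCc2ccccc2)cc(OC)c1)OC(C)=O | intermediate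
16 | (2R)-1-(3-hydroxy-5-methoxyphenyl)-8-oxotridecan-2-yl acetate (CNP0302149.1) | CCCCCC(=O)CCCCC[C@H](Cc1cc(O)cc(OC)c1)OC(C)=O | target

**Step count**

Total: 8 steps (2 for the keto olefin, 4 for the aryl fragment, the coupling, the deprotection). Longest linear sequence: 6 steps, from 7 through steps 3, 4, 5, 6, 7 and 8.

**Steps most likely to fail**

Step 7. The nickel hydride may reduce the C–Br bond of 14 before the olefin is engaged (hydrodehalogenation), the phosphate may induce loss of HBr during a slow coupling, or hydrometalation may lag so that selectivity erodes. The fallback makes the same C2–C3 bond by a stereoconvergent Negishi cross-coupling with a preformed organozinc reagent, which takes both the hydride source and the base out of the flask. It sets out from 6 and comes back to the route at 15. Radical anti-Markovnikov addition of HBr to 6 (HBr, dibenzoyl peroxide, hexane, 0 °C) should give 1-bromoundecan-6-one F1. Zinc insertion (Zn dust, cat. I2, DMA, 70 °C) should convert it into (6-oxoundecyl)zinc bromide F2, a reagent class that tolerates ketones. Coupling of F2 with freshly made 14 under NiBr2·glyme and the same chiral bis(oxazoline) ligand (THF/DMA, −10 °C) should then give 15.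

Step 6. The bromo acetate may lose HBr towards the conjugated enol acetate, or ionise under the Lewis acid and be attacked by the electron-rich arene, so that no usable electrophile reaches the coupling. The fallback abandons the bromo acetate and sets C2 by reagent-controlled allylation. It sets out from 12 and comes back to the route at 16.
- Brown allylation of 12 with (+)-B-allyldiisopinocampheylborane, the reagent of the (−)-α-pinene series (Et2O, −78 °C; NaOH/H2O2), should by the usual facial preference of this reagent class give (2R)-1-[3-(benzyloxy)-5-methoxyphenyl]pent-4-en-2-ol F3.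
- Acetylation (Ac2O, pyridine, cat. DMAP) gives (2R)-1-[3-(benzyloxy)-5-methoxyphenyl]pent-4-en-2-yl acetate F4.
- The partner dec-1-en-5-one F5 is made from 2 and commercial but-3-enylmagnesium bromide by the Weinreb ketone synthesis of step 2.
- Olefin cross-metathesis of F4 with an excess of F5 (second-generation Hoveyda–Grubbs catalyst, CH2Cl2, 40 °C) should give (2R)-1-[3-(benzyloxy)-5-methoxyphenyl]-8-oxotridec-4-en-2-yl acetate F6 as an olefin mixture.
- Hydrogenation (H2, 10% Pd/C, EtOAc) saturates the C4–C5 double bond and removes the benzyl group in one operation, giving 16.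

Step 5. The enolisable arylacetaldehyde may undergo self-aldol condensation and air oxidation under the aqueous acid of the enol ether hydrolysis. The fallback reaches the aldehyde under neutral, anhydrous conditions by oxidation of the primary alcohol. It sets out from 8 and comes back to the route at 12. Wittig methylenation of 8 (Ph3PCH3Br, KOtBu, THF, 0 °C) should give 1-(benzyloxy)-3-ethenyl-5-methoxybenzene F7. Anti-Markovnikov hydroboration–oxidation (9-BBN, THF; NaOH/H2O2) gives 2-[3-(benzyloxy)-5-methoxyphenyl]ethan-1-ol F8. Dess–Martin oxidation (NaHCO3, CH2Cl2, 0 °C) then delivers 12 for immediate use.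

**Further compounds**

F1 | step 7 | 1-bromoundecan-6-one | CCCCCC(=O)CCCCCBr
F2 | step 7 | (6-oxoundecyl)zinc bromide | CCCCCC(=O)CCCCC[Zn]Br
F3 | step 6 | (2R)-1-[3-(benzyloxy)-5-methoxyphenyl]pent-4-en-2-ol | C=CC[C@H](Cc1cc(OCc2ccccc2)cc(OC)c1)O
F4 | step 6 | (2R)-1-[3-(benzyloxy)-5-methoxyphenyl]pent-4-en-2-yl acetate | C=CC[C@H](Cc1cc(OCc2ccccc2)cc(OC)c1)OC(C)=O
F5 | step 6 | dec-1-en-5-one | C=CCCC(=O)CCCCC
F6 | step 6 | (2R)-1-[3-(benzyloxy)-5-methoxyphenyl]-8-oxotridec-4-en-2-yl acetate, E/Z mixture | CCCCCC(=O)CCC=CC[C@H](Cc1cc(OCc2ccccc2)cc(OC)c1)OC(C)=O
F7 | step 5 | 1-(benzyloxy)-3-ethenyl-5-methoxybenzene | C=Cc1cc(OC)cc(OCc2ccccc2)c1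
F8 | step 5 | 2-[3-(benzyloxy)-5-methoxyphenyl]ethan-1-ol | OCCc1cc(OC)cc(OCc2ccccc2)c1
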